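1. Saturday's flask started with more electrophile than Monday's, 0.040 M against 0.030 M, yet at 10.0 min the two held nearly the same share of it, 20.9% and 21.1%. Here the electrophile meets nucleophile dissolving from the held gas, giving product and acid set free.

| flask | electrophile | free base | gas | remark | time |
|---|---|---|---|---|---|
| Monday's | 0.030 M | 0.80 equiv | 5.5 mM (held) | run made earlier |  |
| Saturday's | 0.040 M | 0.80 equiv | 5.5 mM (held) | run made earlier |  |
| midnight | 0.020 M | 1.80 equiv | 5.5 mM (held) |  | 15 min |
| autumn | 0.020 M | 1.20 equiv | 5.5 mM (held) |  | 15 min |
| spring | 0.020 M | 0.800 equiv | 5.5 mM (held) |  | 15 min |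

| run | time / min | electrophile / % | product / % |
|---|---|---|---|
| Monday's | 0.667 | 91.4 | 8.1 |
| Monday's | 1.50 | 80.4 | 18.8 |
| Monday's | 4.00 | 54.6 | 45.2 |
| Monday's | 10.0 | 21.1 | 79.4 |
| Saturday's | 0.667 | 91.8 | 8.1 |
| Saturday's | 1.50 | 82.4 | 17.6 |
| Saturday's | 4.00 | 57.1 | 44.4 |
| Saturday's | 10.0 | 20.9 | 77.7 |

(readings scatter by 0.5 percentage points)

- at the start none of nucleophile is dissolved
- candidate steps: acid set free + free base <-> salt of the base; gas <-> nucleophile; electrophile + nucleophile -> acid set free + product; nucleophile + acid set free <-> protonated nucleophile

* part of the electrophile that has reacted at the end, midnight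
* part of the electrophile that has reacted at the end, autumn
* part of the electrophile that has reacted at the end, spring
* what raising the equivalents of free base from its lowest to its highest value here does to the part of the electrophile that has reacted (changes below 5 percentage points count as none) (no change / it falls / it rises)

2. A share that does not follow the charge is the mark of pseudo-first-order decay, and [nucleophile] cannot have come from a stock, for Saturday's flask made 31.1 mM of product by then, more than the saturation value of 5.5 mM, so the gas kept feeding it, on average at no less than 3.11 mM min⁻¹, a floor that counts the nucleophile ending in product and none that acid set free may bind.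

3. We therefore work in logarithms and read the decade rate, the powers of ten by which [electrophile] falls per minute, between 4.00 min and 10.0 min: Monday's gives 0.0688 min⁻¹, Saturday's 0.0727 min⁻¹, and their mean is 0.0708 min⁻¹.

4. Spring differs from Monday's in a smaller charge and a longer time, so over 15 min we reckon 1.06 decades, leaving 8.67% and 91.3% reacted.

5. Spring's acid, 18.3 mM, exceeds its charged free base, 16.0 mM, which the runs do not reach; but when the electrophile has fallen to that point, spring makes acid at 0.652 mM min⁻¹, and even with a second nucleophile lost to each acid the demand of 1.30 mM min⁻¹ stays below that floor on Saturday's feed, so we give all three flasks our figure.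

6. The forecast gave 91% (89% to 93%) for midnight, 91% (89% to 93%) for autumn and 90% (83% to 92%) for spring, below our figure there, with no change as the trend, and called spring “the least certain value”.

7. The flasks give 91.8%, 91.8% and 91.8%, so no change, the change being 0.026 percentage points.

    acid set free + free base ⇌ salt of the base, settled at all times (K = 23000 M⁻¹)
    gas ⇌ nucleophile, rate k2*(csat - [nucleophile]) (kL = 0.170 s⁻¹)
    electrophile + nucleophile → acid set free + product (k = 0.530 M⁻¹ s⁻¹)
    nucleophile + acid set free ⇌ protonated nucleophile, settled at all times (K = 1.20 × 10⁶ M⁻¹)

Spring's end corresponds to a decade rate of 0.0722 min⁻¹, beside the 0.0708 min⁻¹ read earlier. At 15.0 min spring still holds 94.2% of its free base unbound and 5.44 mM of nucleophile, with 17.4 mM of protonated nucleophile against 0.925 mM of salt of the base. The neighbour is midnight stopped at 4.0 min: the decade rate gives 0.283 decades, hence 52.1% of the electrophile left, and that flask holds 53.3%.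

(Readings and results were generated by integration on assumed constants, and the scatter is random.)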